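In a one-step world the free catalyst never tires, the left-handed substrate goes with the coupling partner to left-handed product, and the right-handed substrate stands by, so this kinetic resolution ends at 0.5 of the pair charged. At a fixed conversion the left-handed substrate is then the same for any catalyst charge, so doubling the catalyst gives a factor of 2. That was my zero.

all flasks: left-handed substrate 0.010 M; right-handed substrate 0.010 M

| run | coupling partner | free catalyst | remark |
|---|---|---|---|
| Saturday's | 10 mM | 2.5 µM | run made earlier |
| Sunday's | 10 mM | 3.8 µM | run made earlier |
| flask | 10.0 mM | 5.0 µM |  |

| run | time / d | left-handed product / % |
|---|---|---|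
| Saturday's | 0.250 | 7.2 |
| Saturday's | 0.417 | 10.0 |
| Saturday's | 0.625 | 10.7 |
| Saturday's | 1.04 | 14.0 |
| Saturday's | 1.67 | 16.2 |
| Saturday's | 3.00 | 18.1 |
| Sunday's | 0.208 | 9.4 |
| Sunday's | 0.625 | 16.6 |
| Sunday's | 1.04 | 18.8 |
| Sunday's | 1.67 | 21.6 |
| Sunday's | 2.50 | 22.9 |
| Sunday's | 3.00 | 24.1 |

(scatter of a reading: 0.5 percentage points)

- free catalyst is single-handed; left-handed substrate and right-handed substrate are mirror images of each other, charged as a racemate, each of them at the stated concentration
- no earlier run changes the charge of coupling partner; that part of a forecast is a guess

- apparent order in coupling partner when 20 % of the left-handed substrate and right-handed substrate together are converted (percent change of the rate of making left-handed product for one percent more coupling partner charged)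
- factor on the rate of making left-handed product when 20 % of the left-handed substrate and right-handed substrate together are converted if free catalyst is charged twice over

The runs left that world: Saturday's stood at 18.1 % after 3.00 d and Sunday's at 24.1 % after 3.00 d, both still creeping. So I added one more step, a catalyst lost as it works. Saturday's run gave 0.180 µM⁻¹ and Sunday's 0.173 µM⁻¹, mean 0.176 µM⁻¹. I called this the reach: the logarithm of left-handed substrate charged over left-handed substrate left, per unit of catalyst lost, taking the catalyst at those last readings as lost.

In the new flask, reaching 20 % of the pair is a logarithmic drop of 0.511, which costs 2.90 µM of the 5.0 µM charged. A doubled charge pays the same cost, so it keeps 7.10 µM against 2.10 µM, and I reckoned a factor of 3.38.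

Then came the rest. No run changes the coupling partner, so I guessed that the catalyst's loss takes it as the main step does, which keeps it out of the reach. At the fixed conversion the order then comes from depletion: in the new flask I counted 4.00 mM of the 10.0 mM charged as taken by the main step, and I reckoned an order of 1.67.

The forecast gave an order of 1.9 (0.7 to 3), above mine, and a factor of 3.2 (2.5 to 3.9), below mine, noting “The order in coupling partner is a guess”.

The flask gave an order of 1.7 and a factor of 3.43, with the conversion reached at 0.615 d, and it ran by these steps:

    coupling partner + free catalyst + left-handed substrate → free catalyst + left-handed product (k = 1.40 × 10⁶ L² mol⁻² h⁻¹)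
    coupling partner + free catalyst + right-handed substrate → free catalyst + right-handed product (k = 18000 L² mol⁻² h⁻¹)
    2 coupling partner → self-condensation product (k = 0.330 L mol⁻¹ h⁻¹)
    coupling partner + free catalyst → spent catalyst (k = 7.80 L mol⁻¹ h⁻¹)

At the start the flask used coupling partner 11 times as fast in the main step as in self-condensation. The reach, multiplied by the flask's catalyst charge, gives a logarithmic drop of 0.880, from which I reckoned left-handed product at 29.3 % of the pair for that charge wholly lost. After 30.0 d the flask held 29.6 % left-handed product, with spent catalyst at >99.9 %.

The data were generated by integration with made-up constants, noise included.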